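The butenolide (ring A: O1, C2, C3, C4, C5) is cut at the C3–C4 bond. C5 carries CO2CH3 and its neighbour C4 can be written as a second ester carbon, so C5 becomes the central carbon of an O-acylated 2-(arylmethyl)malonate. One Dieckmann closure of the alkoxyacetate enolate onto a single CO2CH3 group then forms C3–C4, closes ring A and fixes the quaternary centre C5. The precursor is the dimethyl malonate that carries the silyl-protected dihydrobenzofuranylmethyl group and a (1-phenylethoxy)acetoxy group on the same carbon; the chiral ether is the only source of group selectivity. Triflation, Suzuki coupling at C4 and one deprotection complete the target.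

Key step: step 11

Remark: ring A is numbered as a furan-2(5H)-one (O1, C2=O, C3, C4, C5), C2′ is the dihydrobenzofuran stereocentre, and the target is read from its SMILES as (5S,2′S); the sense of induction at C5 in step 11 cannot be predicted with confidence, so the enantiomer of alcohol 1 that leads to (5S)-18 is chosen by trial; Ar1CH2 stands for {(2S)-2-[2-(triethylsilyloxy)propan-2-yl]-2,3-dihydro-1-benzofuran-5-yl}methyl.

Step 1
Reactants: 1 1-phenylethanol; 2 bromoacetic acid
Product: 3 (1-phenylethoxy)acetic acid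
Conditions: NaH (3 equiv), THF, 0 °C → reflux; then aq HCl
Reagents that add atoms: none
Why: Williamson ether synthesis in which the sodium alkoxide of 1 displaces bromide from sodium bromoacetate at the CH2 carbon, so the C–O bond of the stereocentre is never broken and its configuration is kept.

Step 2
Reactants: 3 (1-phenylethoxy)acetic acid; 4 dimethyl bromomalonate
Product: 5 dimethyl 2-{[(1-phenylethoxy)acetyl]oxy}malonate
Conditions: Cs2CO3 (0.5 equiv, acid in slight excess), DMF, 0 °C → rt
Reagents that add atoms: none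
Why: Carboxylate O-alkylation (SN2 displacement of the activated bromide of 4 by the caesium salt of 3) is a standard entry to acyloxymalonates, and the absence of excess base keeps the acidic product C–H from reacting on.

Step 3
Reactants: 6 methyl 4-hydroxybenzoate; 7 1-bromo-3-methylbut-2-ene (prenyl bromide)
Product: 8 methyl 4-hydroxy-3-(3-methylbut-2-en-1-yl)benzoate
Conditions: NaH (1.0 equiv), toluene, 0 °C → rt; then 7, rt → 60 °C
Reagents that add atoms: none
Why: Ortho C-alkylation of a sodium phenoxide in a non-polar solvent (phenoxide C-prenylation), where the tight ion pair steers the allylic bromide to the ring carbon next to oxygen and the para position is blocked by the ester.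

Step 4
Reactants: 8 methyl 4-hydroxy-3-(3-methylbut-2-en-1-yl)benzoate
Product: 9 methyl 3-(3-methylbut-2-en-1-yl)-4-[(triisopropylsilyl)oxy]benzoate
Conditions: i-Pr3SiCl, imidazole, DMF, rt
Reagents that add atoms: triisopropylsilyl chloride, CC(C)[Si](Cl)(C(C)C)C(C)C
Why: Silyl ether formation masks the phenoxide, which would otherwise be oxidised or open the epoxide too early under the basic epoxidation conditions, and the triisopropylsilyl ether tolerates pH 10.

Step 5
Reactants: 9 methyl 3-(3-methylbut-2-en-1-yl)-4-[(triisopropylsilyl)oxy]benzoate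
Product: 10 methyl 3-{[(2R)-3,3-dimethyloxiran-2-yl]methyl}-4-[(triisopropylsilyl)oxy]benzoate
Conditions: D-fructose-derived Shi ketone (1,2:4,5-di-O-isopropylidene-β-D-erythro-2,3-hexodiulo-2,6-pyranose, 0.3 equiv), KHSO5 (as 2KHSO5·KHSO4·K2SO4), K2CO3, Bu4NHSO4 (cat.), MeCN–CH2(OMe)2 / aq Na2B4O7 buffer (pH ~10.5), 0 °C
Reagents that add atoms: potassium peroxymonosulfate, [K+].[O-]S(=O)(=O)OO
Why: Shi epoxidation, in which the dioxirane of the chiral ketone transfers oxygen through a spiro transition state that for an alkene of the type RCH2CH=C(CH3)2 should give the (R)-epoxide, the precursor of C2′.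

Step 6
Reactants: 10 methyl 3-{[(2R)-3,3-dimethyloxiran-2-yl]methyl}-4-[(triisopropylsilyl)oxy]benzoate
Product: 12 methyl (2S)-2-(2-hydroxypropan-2-yl)-2,3-dihydro-1-benzofuran-5-carboxylate, via epoxy phenoxide 11 (not isolated)
Conditions: Bu4NF (1.2 equiv), THF, 0 → 50 °C
Reagents that add atoms: none
Why: Fluoride desilylation frees the phenoxide, which opens the epoxide by 5-exo-tet SN2 attack at the secondary carbon with inversion (intramolecular epoxide opening), so the (R)-epoxide becomes the (2S)-dihydrobenzofuran bearing the tertiary alcohol.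

Step 7
Reactants: 12 methyl (2S)-2-(2-hydroxypropan-2-yl)-2,3-dihydro-1-benzofuran-5-carboxylate
Product: 13 methyl (2S)-2-{2-[(triethylsilyl)oxy]propan-2-yl}-2,3-dihydro-1-benzofuran-5-carboxylate
Conditions: Et3SiOTf (1.5 equiv), 2,6-lutidine, CH2Cl2, −78 → 0 °C
Reagents that add atoms: triethylsilyl triflate, CC[Si](CC)(CC)OS(=O)(=O)C(F)(F)F
Why: Silylation of a hindered tertiary alcohol with a silyl triflate and a hindered pyridine base (silyl ether formation) removes the only O–H before the enolate chemistry.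

Step 8
Reactants: 13 methyl (2S)-2-{2-[(triethylsilyl)oxy]propan-2-yl}-2,3-dihydro-1-benzofuran-5-carboxylate
Product: 14 [(2S)-2-{2-[(triethylsilyl)oxy]propan-2-yl}-2,3-dihydro-1-benzofuran-5-yl]methanol
Conditions: i-Bu2AlH (2.5 equiv), CH2Cl2, −78 → 0 °C; aqueous work-up
Reagents that add atoms: none
Why: Hydride reduction of an aromatic methyl ester to the benzylic alcohol (ester reduction) leaves the silyl ether and the aryl ether untouched.

Step 9
Reactants: 14 [(2S)-2-{2-[(triethylsilyl)oxy]propan-2-yl}-2,3-dihydro-1-benzofuran-5-yl]methanol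
Product: 15 (2S)-5-(bromomethyl)-2-{2-[(triethylsilyl)oxy]propan-2-yl}-2,3-dihydro-1-benzofuran
Conditions: CBr4, PPh3, CH2Cl2, 0 °C; used at once
Reagents that add atoms: carbon tetrabromide, BrC(Br)(Br)Br
Why: Appel reaction, in which the oxyphosphonium salt of the primary benzylic alcohol is displaced by bromide under near-neutral conditions that the tertiary silyl ether tolerates.

Step 10
Reactants: 5 dimethyl 2-{[(1-phenylethoxy)acetyl]oxy}malonate; 15 (2S)-5-(bromomethyl)-2-{2-[(triethylsilyl)oxy]propan-2-yl}-2,3-dihydro-1-benzofuran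
Product: 16 dimethyl 2-(Ar1CH2)-2-{[(1-phenylethoxy)acetyl]oxy}malonate
Conditions: Cs2CO3 (1.2 equiv), DMF, 0 °C → rt
Reagents that add atoms: none
Why: Malonate alkylation, in which the carbonate deprotonates only the doubly activated C–H of 5 and the soft enolate is benzylated by SN2 reaction to give the prochiral quaternary carbon, while the far less acidic OCH2 protons stay untouched.

Step 11
Reactants: 16 dimethyl 2-(Ar1CH2)-2-{[(1-phenylethoxy)acetyl]oxy}malonate
Product: 18 methyl (5S)-4-hydroxy-2-oxo-3-(1-phenylethoxy)-5-(Ar1CH2)-2,5-dihydrofuran-5-carboxylate, via keto lactone 17 (not isolated)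
Conditions: LiN(SiMe3)2 (2.2 equiv), THF, −78 → −40 °C; then cold 0.5 M HCl
Reagents that add atoms: none
Why: Proposed new method: LiN(SiMe3)2 deprotonates the only enolisable position, the OCH2 group of the alkoxyacetate, to the chelated (Z)-lithium enolate, whose carbon adds to one malonate C=O; loss of methoxide gives keto lactone 17, which is deprotonated at once to the tetronate, so the closure cannot revert and C5 is fixed. The closest known reaction is the Dieckmann cyclisation of α-acyloxy esters to tetronic acids, which has not yet been asked to choose between two ester groups on a prochiral carbon. Ring A closes in the 5-(enolendo)-exo-trig mode, formally disfavoured but routine for tetronic acids. C5 is controlled by the 1-phenylethyl ether (from the appropriate enantiomer of 1) on the enolate carbon: with lithium bridging the enolate oxygen and the attacked carbonyl, the closure passes through a compact envelope in which the phenyl group screens one enolate face and the spectator CO2CH3 lies beside the reacting carbonyl on lithium while the arylmethyl group points outward, so each enolate face is paired with one ester group. The step needs group selectivity between the two diastereotopic CO2CH3 groups; its level and sense are open, the configuration is to be assigned on 18, and because the two C5 epimers are diastereomers a minor one should be removable by chromatography.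

Step 12
Reactants: 18 methyl (5S)-4-hydroxy-2-oxo-3-(1-phenylethoxy)-5-(Ar1CH2)-2,5-dihydrofuran-5-carboxylate
Product: 19 methyl (5S)-2-oxo-3-(1-phenylethoxy)-5-(Ar1CH2)-4-{[(trifluoromethyl)sulfonyl]oxy}-2,5-dihydrofuran-5-carboxylate
Conditions: Tf2O (1.2 equiv), i-Pr2NEt, CH2Cl2, −78 °C
Reagents that add atoms: triflic anhydride, O=S(=O)(OS(=O)(=O)C(F)(F)F)C(F)(F)F
Why: Enol triflate formation, in which the acidic C4 enol of the tetronic acid is O-sulfonylated at low temperature by Tf2O and a hindered amine without harm to the silyl ether or the enol ether.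

Step 13
Reactants: 19 methyl (5S)-2-oxo-3-(1-phenylethoxy)-5-(Ar1CH2)-4-{[(trifluoromethyl)sulfonyl]oxy}-2,5-dihydrofuran-5-carboxylate; 20 [4-(benzyloxy)phenyl]boronic acid
Product: 21 methyl (5S)-4-[4-(benzyloxy)phenyl]-2-oxo-3-(1-phenylethoxy)-5-(Ar1CH2)-2,5-dihydrofuran-5-carboxylate
Conditions: Pd(PPh3)4 (5 mol%), K3PO4 (finely ground), 1,4-dioxane, 80 °C
Reagents that add atoms: none
Why: Suzuki–Miyaura coupling, in which zerovalent palladium inserts readily into the electron-poor C4–OTf bond of the tetronate triflate and K3PO4 in dioxane mediates transmetalation while sparing triflate and esters from hydrolysis; C5 is not involved.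

Step 14
Reactants: 21 methyl (5S)-4-[4-(benzyloxy)phenyl]-2-oxo-3-(1-phenylethoxy)-5-(Ar1CH2)-2,5-dihydrofuran-5-carboxylate
Product: 23 methyl (5S)-3-hydroxy-5-{[(2S)-2-(2-hydroxypropan-2-yl)-2,3-dihydro-1-benzofuran-5-yl]methyl}-4-(4-hydroxyphenyl)-2-oxo-2,5-dihydrofuran-5-carboxylate, via silyl ether 22 (not isolated)
Conditions: H2 (1 atm), Pd/C (10 wt% Pd), MeOH, rt; filter; then 0.1 M HCl in MeOH–H2O, rt
Reagents that add atoms: none
Why: Hydrogenolysis over Pd/C cleaves both benzylic C–O bonds (the benzyl aryl ether and the 1-phenylethyl enol ether, whose oxygen is a good leaving group), and mild acid in methanol then removes the triethylsilyl ether (acidic desilylation) without touching methyl ester, lactone or stereocentres.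

Compound list
1 | 1-phenylethanol (one enantiomer; the SMILES omit its stereocentre here and in the ethers made from it) | CC(O)c1ccccc1 | starting material
2 | bromoacetic acid | OC(=O)CBr | starting material
3 | (1-phenylethoxy)acetic acid | CC(OCC(=O)O)c1ccccc1 | intermediate
4 | dimethyl bromomalonate | COC(=O)C(Br)C(=O)OC | starting material
5 | dimethyl 2-{[(1-phenylethoxy)acetyl]oxy}malonate | COC(=O)C(OC(=O)COC(C)c1ccccc1)C(=O)OC | intermediate
6 | methyl 4-hydroxybenzoate | COC(=O)c1ccc(O)cc1 | starting material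
7 | 1-bromo-3-methylbut-2-ene (prenyl bromide) | CC(C)=CCBr | starting material
8 | methyl 4-hydroxy-3-(3-methylbut-2-en-1-yl)benzoate | COC(=O)c1ccc(O)c(CC=C(C)C)c1 | intermediate
9 | methyl 3-(3-methylbut-2-en-1-yl)-4-[(triisopropylsilyl)oxy]benzoate | COC(=O)c1ccc(O[Si](C(C)C)(C(C)C)C(C)C)c(CC=C(C)C)c1 | intermediate
10 | methyl 3-{[(2R)-3,3-dimethyloxiran-2-yl]methyl}-4-[(triisopropylsilyl)oxy]benzoate | COC(=O)c1ccc(O[Si](C(C)C)(C(C)C)C(C)C)c(C[C@H]2OC2(C)C)c1 | intermediate
11 | methyl 3-{[(2R)-3,3-dimethyloxiran-2-yl]methyl}-4-hydroxybenzoate (present as its tetrabutylammonium phenoxide) | COC(=O)c1ccc(O)c(C[C@H]2OC2(C)C)c1 | intermediate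
12 | methyl (2S)-2-(2-hydroxypropan-2-yl)-2,3-dihydro-1-benzofuran-5-carboxylate | COC(=O)c1ccc2c(c1)C[C@@H](C(C)(C)O)O2 | intermediate
13 | methyl (2S)-2-{2-[(triethylsilyl)oxy]propan-2-yl}-2,3-dihydro-1-benzofuran-5-carboxylate | COC(=O)c1ccc2c(c1)C[C@@H](C(C)(C)O[Si](CC)(CC)CC)O2 | intermediate
14 | [(2S)-2-{2-[(triethylsilyl)oxy]propan-2-yl}-2,3-dihydro-1-benzofuran-5-yl]methanol | OCc1ccc2c(c1)C[C@@H](C(C)(C)O[Si](CC)(CC)CC)O2 | intermediate
15 | (2S)-5-(bromomethyl)-2-{2-[(triethylsilyl)oxy]propan-2-yl}-2,3-dihydro-1-benzofuran | BrCc1ccc2c(c1)C[C@@H](C(C)(C)O[Si](CC)(CC)CC)O2 | intermediate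
16 | dimethyl 2-(Ar1CH2)-2-{[(1-phenylethoxy)acetyl]oxy}malonate | COC(=O)C(Cc1ccc2c(c1)C[C@@H](C(C)(C)O[Si](CC)(CC)CC)O2)(C(=O)OC)OC(=O)COC(C)c1ccccc1 | intermediate
17 | methyl (5S)-2,4-dioxo-3-(1-phenylethoxy)-5-(Ar1CH2)oxolane-5-carboxylate (both C3 epimers) | COC(=O)[C@@]1(Cc2ccc3c(c2)C[C@@H](C(C)(C)O[Si](CC)(CC)CC)O3)OC(=O)C(OC(C)c4ccccc4)C1=O | intermediate
18 | methyl (5S)-4-hydroxy-2-oxo-3-(1-phenylethoxy)-5-(Ar1CH2)-2,5-dihydrofuran-5-carboxylate | COC(=O)[C@@]1(Cc2ccc3c(c2)C[C@@H](C(C)(C)O[Si](CC)(CC)CC)O3)OC(=O)C(OC(C)c4ccccc4)=C1O | intermediate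
19 | methyl (5S)-2-oxo-3-(1-phenylethoxy)-5-(Ar1CH2)-4-{[(trifluoromethyl)sulfonyl]oxy}-2,5-dihydrofuran-5-carboxylate | COC(=O)[C@@]1(Cc2ccc3c(c2)C[C@@H](C(C)(C)O[Si](CC)(CC)CC)O3)OC(=O)C(OC(C)c4ccccc4)=C1OS(=O)(=O)C(F)(F)F | intermediate
20 | [4-(benzyloxy)phenyl]boronic acid | OB(O)c1ccc(OCc2ccccc2)cc1 | starting material
21 | methyl (5S)-4-[4-(benzyloxy)phenyl]-2-oxo-3-(1-phenylethoxy)-5-(Ar1CH2)-2,5-dihydrofuran-5-carboxylate | COC(=O)[C@@]1(Cc2ccc3c(c2)C[C@@H](C(C)(C)O[Si](CC)(CC)CC)O3)OC(=O)C(OC(C)c4ccccc4)=C1c1ccc(OCc5ccccc5)cc1 | intermediate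
22 | methyl (5S)-3-hydroxy-4-(4-hydroxyphenyl)-2-oxo-5-(Ar1CH2)-2,5-dihydrofuran-5-carboxylate | COC(=O)[C@@]1(Cc2ccc3c(c2)C[C@@H](C(C)(C)O[Si](CC)(CC)CC)O3)OC(=O)C(O)=C1c1ccc(O)cc1 | intermediate
23 | methyl (5S)-3-hydroxy-5-{[(2S)-2-(2-hydroxypropan-2-yl)-2,3-dihydro-1-benzofuran-5-yl]methyl}-4-(4-hydroxyphenyl)-2-oxo-2,5-dihydrofuran-5-carboxylate (CNP0280395.4) | COC(=O)[C@@]1(Cc2ccc3c(c2)C[C@@H](C(C)(C)O)O3)OC(=O)C(O)=C1c1ccc(O)cc1 | target

Total step count: 14 (branch A, steps 1–2; branch B, steps 3–9; joined in step 10).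
Longest linear sequence: 12 steps (6 → 23, steps 3–14).

Steps most likely to fail

1. Step 11 (Proposed new method). The enolate may distinguish poorly between the two diastereotopic CO2CH3 groups, or it may fragment to an alkoxyketene and the tartronate alkoxide before it closes. The fallback below is for low selectivity or a failed closure and uses known chemistry only. It sets out from bromide 15 and comes back to the route at 21, so steps 10–13 are bypassed and C5 is set before ring A exists. Purchasable methyl 3-[4-(benzyloxy)phenyl]-3-oxopropanoate (COC(=O)CC(=O)c1ccc(OCc2ccccc2)cc1) is C-alkylated with 15 (K2CO3, acetone) to give methyl 2-(Ar1CH2)-3-[4-(benzyloxy)phenyl]-3-oxopropanoate F1. A catalytic enantioselective α-hydroxylation of this β-keto ester (TiCl2(TADDOLato) catalyst, 2-(phenylsulfonyl)-3-phenyloxaziridine) should give methyl (2S)-2-hydroxy-2-(Ar1CH2)-3-[4-(benzyloxy)phenyl]-3-oxopropanoate F2; any minor C5 epimer is a diastereomer and can be separated. Steglich esterification of the tertiary alcohol with acid 3 (DCC, DMAP, CH2Cl2) gives methyl (2S)-2-(Ar1CH2)-3-[4-(benzyloxy)phenyl]-3-oxo-2-{[(1-phenylethoxy)acetyl]oxy}propanoate F3. DBU in MeCN then brings about the intramolecular aldol condensation of the α-acyloxy aryl ketone (Knoevenagel-type butenolide closure) and delivers 21, in which the phenylethyl group serves only as a protecting group.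

2. Step 13. The vinylogous acyl triflate may lose its sulfonyl group by hydrolysis back to the tetronate, and coupling may be slow at C4, which is flanked by the quaternary C5 and a branched ether. The fallback sets out from 18 and comes back at 21. Bromodehydroxylation of the vinylogous acid with PPh3·Br2 and Et3N (CH2Cl2, 0 °C) gives the hydrolytically robust methyl 4-bromo-2-oxo-3-(1-phenylethoxy)-5-(Ar1CH2)-2,5-dihydrofuran-5-carboxylate F4; the arrangement at C5 is unchanged, and the descriptor reads R only because bromine raises the rank of C4. Base-free Negishi coupling (Pd(PPh3)4 cat., THF, 50 °C) with [4-(benzyloxy)phenyl]zinc chloride F5, made from 1-(benzyloxy)-4-bromobenzene with n-BuLi and ZnCl2, then gives 21.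

3. Step 3. O-Alkylation and double alkylation of the phenoxide may outrun the wanted ortho C-alkylation. The fallback sets out from 6 and comes back at 8. Etherification of 6 with 3-chloro-3-methylbut-1-yne (CC(C)(Cl)C#C; K2CO3, KI, CuI cat., acetone) gives methyl 4-[(2-methylbut-3-yn-2-yl)oxy]benzoate F6. Semihydrogenation (H2, Pd/CaCO3 poisoned with Pb(OAc)2, quinoline) gives methyl 4-[(2-methylbut-3-en-2-yl)oxy]benzoate F7. Aromatic Claisen rearrangement (N,N-diethylaniline, 190 °C) moves the allyl unit to the ortho carbon with allylic transposition and gives 8 with the regiochemistry fixed by the sigmatropic shift.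

Further compounds
F1 | step 11 | methyl 2-(Ar1CH2)-3-[4-(benzyloxy)phenyl]-3-oxopropanoate (C2 epimers) | COC(=O)C(Cc1ccc2c(c1)C[C@@H](C(C)(C)O[Si](CC)(CC)CC)O2)C(=O)c1ccc(OCc2ccccc2)cc1
F2 | step 11 | methyl (2S)-2-hydroxy-2-(Ar1CH2)-3-[4-(benzyloxy)phenyl]-3-oxopropanoate | COC(=O)[C@@](C(=O)c1ccc(OCc2ccccc2)cc1)(Cc1ccc2c(c1)C[C@@H](C(C)(C)O[Si](CC)(CC)CC)O2)O
F3 | step 11 | methyl (2S)-2-(Ar1CH2)-3-[4-(benzyloxy)phenyl]-3-oxo-2-{[(1-phenylethoxy)acetyl]oxy}propanoate | COC(=O)[C@@](C(=O)c1ccc(OCc2ccccc2)cc1)(Cc1ccc2c(c1)C[C@@H](C(C)(C)O[Si](CC)(CC)CC)O2)OC(=O)COC(C)c1ccccc1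
F4 | step 13 | methyl (5R)-4-bromo-2-oxo-3-(1-phenylethoxy)-5-(Ar1CH2)-2,5-dihydrofuran-5-carboxylate | COC(=O)[C@@]1(Cc2ccc3c(c2)C[C@@H](C(C)(C)O[Si](CC)(CC)CC)O3)OC(=O)C(OC(C)c4ccccc4)=C1Br
F5 | step 13 | [4-(benzyloxy)phenyl]zinc chloride | Cl[Zn]c1ccc(OCc2ccccc2)cc1
F6 | step 3 | methyl 4-[(2-methylbut-3-yn-2-yl)oxy]benzoate | COC(=O)c1ccc(OC(C)(C)C#C)cc1
F7 | step 3 | methyl 4-[(2-methylbut-3-en-2-yl)oxy]benzoate | COC(=O)c1ccc(OC(C)(C)C=C)cc1
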